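## Retrosynthetic overview

- The target has two 2,6-dihydroxy-4-methoxyphenyl ketone rings joined by a CH2: ring A (a1 OCH3, a2 H, a3 OH, a4 ketone K1, a5 OH, a6 CH2) and ring C (c1 CH2, c2 OCH3, c3 H, c4 OH, c5 ketone K2, c6 OH). K1 carries ring B (2,4-dihydroxy-6-methylphenyl) and K2 carries ring D; there is no stereocentre.
- The plan rests on ring D, which reads around the ring K2-acyl (d1), CH3 (d2), H (d3), OH (d4), H (d5), OCH3 (d6). This is what a but-2-ynoyl group on c5 leaves after (4+2) addition of 1,1-dimethoxy-3-(trimethylsilyloxy)buta-1,3-diene (new bonds d1–d6 and d2–d3) and loss of methanol.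
- The ynone is made from the ring C aldehyde of a hexabenzylated diarylmethane by propynyl Grignard addition and oxidation. The a6–CH2–c1 bond is made from the ortho-quinone methide of a ring A Mannich base and 2,6-dihydroxy-4-methoxybenzaldehyde, whose two open positions are equivalent.
- K1 is made by adding the ring B aryllithium (from orcinol) to the bis-MOM ether of the same aldehyde and oxidising, so rings A and C both derive from 2,4,6-trihydroxybenzaldehyde.
- Rings A, B and C are bought as arenes; ring D is the only ring built and is closed last, before global hydrogenolysis.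

Key step: step 16

Remark: the target is achiral; the carbinol centres of 8 and 16 form as racemates and are removed by oxidation, so all SMILES carry no stereodescriptors.

## Route

Step 1
Reactants: 1 2,4,6-trihydroxybenzaldehyde
Product: 2 2,6-dihydroxy-4-methoxybenzaldehyde
Conditions: MeI (1.05 equiv), K2CO3 (1.0 equiv), acetone, 0 °C → rt
Reagents that add atoms: iodomethane, CI
Why: Williamson etherification; the 4-hydroxyl is the most acidic (para to the formyl group) and the only one not chelated to the carbonyl oxygen, so one equivalent of base and MeI should give the para monomethyl ether.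

Step 2
Reactants: 2 2,6-dihydroxy-4-methoxybenzaldehyde
Product: 3 4-methoxy-2,6-bis(methoxymethoxy)benzaldehyde
Conditions: MOMCl (3 equiv), i-Pr2NEt (4 equiv), CH2Cl2, 0 → 40 °C
Reagents that add atoms: chloromethyl methyl ether, COCCl
Why: O-alkylation (acetal-type Williamson etherification) of both chelated phenols with the highly reactive MOM chloride should give an aldehyde that tolerates an aryllithium and can later be unmasked by acid without loss of benzyl ethers.

Step 3
Reactants: 4 orcinol (5-methylbenzene-1,3-diol)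
Product: 5 1,3-bis(benzyloxy)-5-methylbenzene
Conditions: BnBr (2.2 equiv), K2CO3, DMF, 60 °C
Reagents that add atoms: benzyl bromide, BrCc1ccccc1
Why: Williamson etherification of both unhindered phenols.

Step 4
Reactants: 5 1,3-bis(benzyloxy)-5-methylbenzene
Product: 6 1,5-bis(benzyloxy)-2-bromo-3-methylbenzene
Conditions: NBS (1.0 equiv), MeCN, 0 °C → rt
Reagents that add atoms: N-bromosuccinimide, O=C1CCC(=O)N1Br
Why: Electrophilic aromatic bromination under ionic conditions should take place ortho to the methyl group and para to a benzyloxy group (two equivalent positions) in preference to the more crowded position between the two benzyloxy groups.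

Step 5
Reactants: 6 1,5-bis(benzyloxy)-2-bromo-3-methylbenzene; 3 4-methoxy-2,6-bis(methoxymethoxy)benzaldehyde
Product: 8 [2,4-bis(benzyloxy)-6-methylphenyl][4-methoxy-2,6-bis(methoxymethoxy)phenyl]methanol (racemic), via aryllithium 7 (not isolated)
Conditions: 6, n-BuLi (1.05 equiv), THF, −78 °C; then 3, −78 → 0 °C; H2O
Reagents that add atoms: none
Why: Bromine–lithium exchange at −78 °C is faster than any benzylic deprotonation, and 1,2-addition of the aryllithium to the MOM-chelating aldehyde (organolithium addition) should give the tetra-ortho-substituted benzhydrol, whose racemic carbinol centre is removed in step 6.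

Step 6
Reactants: 8 [2,4-bis(benzyloxy)-6-methylphenyl][4-methoxy-2,6-bis(methoxymethoxy)phenyl]methanol
Product: 9 [2,4-bis(benzyloxy)-6-methylphenyl][4-methoxy-2,6-bis(methoxymethoxy)phenyl]methanone
Conditions: DMP (1.5 equiv), NaHCO3, CH2Cl2, rt
Reagents that add atoms: none
Why: Dess–Martin oxidation of the crowded doubly benzylic alcohol under buffered conditions keeps MOM and benzyl ethers and creates K1 without a hindered Friedel–Crafts acylation.

Step 7
Reactants: 9 [2,4-bis(benzyloxy)-6-methylphenyl][4-methoxy-2,6-bis(methoxymethoxy)phenyl]methanone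
Product: 10 [2,4-bis(benzyloxy)-6-methylphenyl](2,6-dihydroxy-4-methoxyphenyl)methanone
Conditions: 3 M aq HCl, MeOH–THF, 50 °C
Reagents that add atoms: none
Why: Acid-catalysed acetal cleavage removes both MOM groups, while benzyl aryl ethers are inert to dilute HCl, so only ring A is set free as a phenol.

Step 8
Reactants: 10 [2,4-bis(benzyloxy)-6-methylphenyl](2,6-dihydroxy-4-methoxyphenyl)methanone
Product: 11 [2,4-bis(benzyloxy)-6-methylphenyl]{3-[(dimethylamino)methyl]-2,6-dihydroxy-4-methoxyphenyl}methanone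
Conditions: Me2N=CH2 I (N,N-dimethylmethyleneiminium iodide, 1.05 equiv), CH2Cl2, rt; aq NaHCO3
Reagents that add atoms: N,N-dimethylmethyleneiminium iodide, C=[N+](C)C.[I-]
Why: Mannich reaction; the free phloroglucinol-type ring A is far more nucleophilic than the fully etherified ring B, its two open positions (a2, a6) are equivalent, and the ammonium product is deactivated towards a second aminomethylation.

Step 9
Reactants: 11 [2,4-bis(benzyloxy)-6-methylphenyl]{3-[(dimethylamino)methyl]-2,6-dihydroxy-4-methoxyphenyl}methanone; 2 2,6-dihydroxy-4-methoxybenzaldehyde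
Product: 13 3-({3-[2,4-bis(benzyloxy)-6-methylbenzoyl]-2,4-dihydroxy-6-methoxyphenyl}methyl)-2,6-dihydroxy-4-methoxybenzaldehyde, via ortho-quinone methide 12 (not isolated)
Conditions: 2 (3 equiv), 1,4-dioxane, 100 °C, N2 sweep
Reagents that add atoms: none
Why: Thermal loss of dimethylamine from the ortho-hydroxybenzylamine gives an ortho-quinone methide that the excess phloroglucinol aldehyde should capture at C3 (identical with C5) in a conjugate Friedel–Crafts-type alkylation, the established way to unsymmetrical methylene-bridged acylphloroglucinols.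

Step 10
Reactants: 13 3-({3-[2,4-bis(benzyloxy)-6-methylbenzoyl]-2,4-dihydroxy-6-methoxyphenyl}methyl)-2,6-dihydroxy-4-methoxybenzaldehyde
Product: 14 2,6-bis(benzyloxy)-3-({2,4-bis(benzyloxy)-3-[2,4-bis(benzyloxy)-6-methylbenzoyl]-6-methoxyphenyl}methyl)-4-methoxybenzaldehyde
Conditions: BnBr (6 equiv), K2CO3 (8 equiv), DMF, 60 °C
Reagents that add atoms: benzyl bromide, BrCc1ccccc1
Why: Williamson etherification in a polar aprotic solvent should O-benzylate the four chelated phenols, which removes the acidic protons before the Grignard step and prevents later oxa-Michael closure onto the ynone.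

Step 11
Reactants: 14 2,6-bis(benzyloxy)-3-({2,4-bis(benzyloxy)-3-[2,4-bis(benzyloxy)-6-methylbenzoyl]-6-methoxyphenyl}methyl)-4-methoxybenzaldehyde; 15 1-propynylmagnesium bromide
Product: 16 1-[2,6-bis(benzyloxy)-3-({2,4-bis(benzyloxy)-3-[2,4-bis(benzyloxy)-6-methylbenzoyl]-6-methoxyphenyl}methyl)-4-methoxyphenyl]but-2-yn-1-ol (racemic)
Conditions: 15 (0.5 M in THF, 2 equiv), THF, 0 °C; H2O
Reagents that add atoms: none
Why: Grignard 1,2-addition should occur only at the aldehyde, since K1 is shielded by four ortho substituents; the racemic carbinol centre is removed in step 12.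

Step 12
Reactants: 16 1-[2,6-bis(benzyloxy)-3-({2,4-bis(benzyloxy)-3-[2,4-bis(benzyloxy)-6-methylbenzoyl]-6-methoxyphenyl}methyl)-4-methoxyphenyl]but-2-yn-1-ol
Product: 17 1-[2,6-bis(benzyloxy)-3-({2,4-bis(benzyloxy)-3-[2,4-bis(benzyloxy)-6-methylbenzoyl]-6-methoxyphenyl}methyl)-4-methoxyphenyl]but-2-yn-1-one
Conditions: DMP (1.5 equiv), NaHCO3, CH2Cl2, 0 °C → rt
Reagents that add atoms: none
Why: Dess–Martin oxidation of the benzylic propargylic alcohol should give the ynone cleanly, and with both ortho oxygens benzylated no cyclisation to a chromone or aurone is possible.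

Step 13
Reactants: 18 acetyl chloride; 19 1,1-dichloroethene
Product: 21 4,4-dichlorobut-3-en-2-one, via 4,4,4-trichlorobutan-2-one 20 (not isolated)
Conditions: AlCl3 (1.1 equiv), CH2Cl2, 0 → 20 °C; ice–H2O; distillation (loss of HCl)
Reagents that add atoms: none
Why: Friedel–Crafts-type acylation of the alkene: the acylium ion adds to the CH2 terminus of 1,1-dichloroethene, chloride capture gives the trichloro ketone, and loss of HCl gives the conjugated dichlorovinyl ketone.

Step 14
Reactants: 21 4,4-dichlorobut-3-en-2-one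
Product: 22 4,4-dimethoxybut-3-en-2-one
Conditions: NaOMe (2.1 equiv), MeOH, 0 °C → rt
Reagents that add atoms: sodium methoxide, C[O-].[Na+]
Why: Two successive addition–elimination steps (vinylogous acyl substitution) should replace both β-chlorides by methoxide.

Step 15
Reactants: 22 4,4-dimethoxybut-3-en-2-one
Product: 23 1,1-dimethoxy-3-(trimethylsilyloxy)buta-1,3-diene
Conditions: Me3SiCl (1.3 equiv), Et3N (1.5 equiv), ZnCl2 (cat.), toluene, 40 °C
Reagents that add atoms: chlorotrimethylsilane, C[Si](C)(C)Cl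
Why: Silyl enol ether formation at the methyl group, the only enolisable position of the ketone, gives the 2-silyloxy diene; it is distilled and used at once.

Step 16
Reactants: 17 1-[2,6-bis(benzyloxy)-3-({2,4-bis(benzyloxy)-3-[2,4-bis(benzyloxy)-6-methylbenzoyl]-6-methoxyphenyl}methyl)-4-methoxyphenyl]but-2-yn-1-one; 23 1,1-dimethoxy-3-(trimethylsilyloxy)buta-1,3-diene
Product: 26 [2,6-bis(benzyloxy)-3-({2,4-bis(benzyloxy)-3-[2,4-bis(benzyloxy)-6-methylbenzoyl]-6-methoxyphenyl}methyl)-4-methoxyphenyl](4-hydroxy-2-methoxy-6-methylphenyl)methanone, via cyclohexa-1,4-diene cycloadduct 24 (not isolated), via aryl trimethylsilyl ether 25 (not isolated)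
Conditions: 23 (4 equiv, in portions), toluene, 110 °C, sealed tube; then 1 M aq HCl, THF, rt
Reagents that add atoms: none
Why: The diene has its largest HOMO coefficient on the CH2 terminus and the ynone its largest LUMO coefficient on the methyl-bearing β-carbon, so an asynchronous (4+2) cycloaddition should join these carbons (d2–d3) ahead of the bond between the ketal carbon and the α-carbon (d1–d6), giving cyclohexa-1,4-diene 24. The closest known reaction type is the Diels–Alder benzannulation of 1,1-dialkoxy-3-silyloxybuta-1,3-dienes with acetylenic ketones and esters, which gives resorcinol monoethers. Ring D is closed as a six-membered carbocycle by intermolecular cycloaddition, both new σ-bonds coming from the two π-components, and is aromatised by 1,4-elimination of methanol (d3–H, d6–OCH3) to 25, whose silyl ether is cleaved by dilute acid. No stereocentre is formed. The step needs regioselectivity, which the matched polarisation of diene and ynone secures (OCH3 ortho and OH para to K2), and chemoselectivity, which is secured because the ynone is the only electron-poor π-bond within reach, K1 lying between four ortho substituents. The two ortho benzyloxy groups of ring C shield the ynone carbonyl against 1,2-attack by the ketene acetal and, being ethers, cannot add to the triple bond.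

Step 17
Reactants: 26 [2,6-bis(benzyloxy)-3-({2,4-bis(benzyloxy)-3-[2,4-bis(benzyloxy)-6-methylbenzoyl]-6-methoxyphenyl}methyl)-4-methoxyphenyl](4-hydroxy-2-methoxy-6-methylphenyl)methanone
Product: 27 [3-({3-(2,4-dihydroxy-6-methylbenzoyl)-2,4-dihydroxy-6-methoxyphenyl}methyl)-2,6-dihydroxy-4-methoxyphenyl](4-hydroxy-2-methoxy-6-methylphenyl)methanone (CNP0596095.0)
Conditions: H2 (1 atm), 10% Pd/C, EtOAc–MeOH, rt
Reagents that add atoms: none
Why: Catalytic hydrogenolysis should cleave all six benzyl aryl ethers, while the two diaryl ketones (twisted, and chelated by ortho hydroxyls as these are freed), the aryl methyl ethers and the diarylmethane should be left untouched.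

## Compound list

1 | 2,4,6-trihydroxybenzaldehyde | O=Cc1c(O)cc(O)cc1O | starting material
2 | 2,6-dihydroxy-4-methoxybenzaldehyde | COc1cc(O)c(C=O)c(O)c1 | intermediate
3 | 4-methoxy-2,6-bis(methoxymethoxy)benzaldehyde | COCOc1cc(OC)cc(OCOC)c1C=O | intermediate
4 | orcinol (5-methylbenzene-1,3-diol) | Cc1cc(O)cc(O)c1 | starting material
5 | 1,3-bis(benzyloxy)-5-methylbenzene | Cc1cc(OCc2ccccc2)cc(OCc2ccccc2)c1 | intermediate
6 | 1,5-bis(benzyloxy)-2-bromo-3-methylbenzene | Cc1cc(OCc2ccccc2)cc(OCc2ccccc2)c1Br | intermediate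
7 | [2,4-bis(benzyloxy)-6-methylphenyl]lithium (not isolated) | [Li]c1c(C)cc(OCc2ccccc2)cc1OCc1ccccc1 | intermediate
8 | [2,4-bis(benzyloxy)-6-methylphenyl][4-methoxy-2,6-bis(methoxymethoxy)phenyl]methanol (racemic) | COCOc1cc(OC)cc(OCOC)c1C(O)c1c(C)cc(OCc2ccccc2)cc1OCc1ccccc1 | intermediate
9 | [2,4-bis(benzyloxy)-6-methylphenyl][4-methoxy-2,6-bis(methoxymethoxy)phenyl]methanone | COCOc1cc(OC)cc(OCOC)c1C(=O)c1c(C)cc(OCc2ccccc2)cc1OCc1ccccc1 | intermediate
10 | [2,4-bis(benzyloxy)-6-methylphenyl](2,6-dihydroxy-4-methoxyphenyl)methanone (A–B benzophenone) | COc1cc(O)c(C(=O)c2c(C)cc(OCc3ccccc3)cc2OCc2ccccc2)c(O)c1 | intermediate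
11 | [2,4-bis(benzyloxy)-6-methylphenyl]{3-[(dimethylamino)methyl]-2,6-dihydroxy-4-methoxyphenyl}methanone (Mannich base) | COc1cc(O)c(C(=O)c2c(C)cc(OCc3ccccc3)cc2OCc2ccccc2)c(O)c1CN(C)C | intermediate
12 | 2-[2,4-bis(benzyloxy)-6-methylbenzoyl]-3-hydroxy-5-methoxy-6-methylidenecyclohexa-2,4-dien-1-one (ortho-quinone methide, not isolated) | C=C1C(=O)C(C(=O)c2c(C)cc(OCc3ccccc3)cc2OCc2ccccc2)=C(O)C=C1OC | intermediate
13 | 3-({3-[2,4-bis(benzyloxy)-6-methylbenzoyl]-2,4-dihydroxy-6-methoxyphenyl}methyl)-2,6-dihydroxy-4-methoxybenzaldehyde | COc1cc(O)c(C(=O)c2c(C)cc(OCc3ccccc3)cc2OCc2ccccc2)c(O)c1Cc1c(OC)cc(O)c(C=O)c1O | intermediate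
14 | 2,6-bis(benzyloxy)-3-({2,4-bis(benzyloxy)-3-[2,4-bis(benzyloxy)-6-methylbenzoyl]-6-methoxyphenyl}methyl)-4-methoxybenzaldehyde (hexabenzyl aldehyde) | COc1cc(OCc2ccccc2)c(C(=O)c2c(C)cc(OCc3ccccc3)cc2OCc2ccccc2)c(OCc2ccccc2)c1Cc1c(OC)cc(OCc2ccccc2)c(C=O)c1OCc1ccccc1 | intermediate
15 | 1-propynylmagnesium bromide | CC#C[Mg]Br | starting material
16 | 1-[2,6-bis(benzyloxy)-3-({2,4-bis(benzyloxy)-3-[2,4-bis(benzyloxy)-6-methylbenzoyl]-6-methoxyphenyl}methyl)-4-methoxyphenyl]but-2-yn-1-ol (racemic) | COc1cc(OCc2ccccc2)c(C(=O)c2c(C)cc(OCc3ccccc3)cc2OCc2ccccc2)c(OCc2ccccc2)c1Cc1c(OC)cc(OCc2ccccc2)c(C(O)C#CC)c1OCc1ccccc1 | intermediate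
17 | 1-[2,6-bis(benzyloxy)-3-({2,4-bis(benzyloxy)-3-[2,4-bis(benzyloxy)-6-methylbenzoyl]-6-methoxyphenyl}methyl)-4-methoxyphenyl]but-2-yn-1-one (hexabenzyl ynone) | COc1cc(OCc2ccccc2)c(C(=O)c2c(C)cc(OCc3ccccc3)cc2OCc2ccccc2)c(OCc2ccccc2)c1Cc1c(OC)cc(OCc2ccccc2)c(C(=O)C#CC)c1OCc1ccccc1 | intermediate
18 | acetyl chloride | CC(=O)Cl | starting material
19 | 1,1-dichloroethene | C=C(Cl)Cl | starting material
20 | 4,4,4-trichlorobutan-2-one (not isolated) | CC(=O)CC(Cl)(Cl)Cl | intermediate
21 | 4,4-dichlorobut-3-en-2-one | CC(=O)C=C(Cl)Cl | intermediate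
22 | 4,4-dimethoxybut-3-en-2-one | CC(=O)C=C(OC)OC | intermediate
23 | 1,1-dimethoxy-3-(trimethylsilyloxy)buta-1,3-diene | COC(OC)=CC(=C)O[Si](C)(C)C | intermediate
24 | hexabenzyl ring C aryl 6,6-dimethoxy-2-methyl-4-(trimethylsilyloxy)cyclohexa-1,4-dien-1-yl ketone (cycloadduct, not isolated) | COc1cc(OCc2ccccc2)c(C(=O)c2c(C)cc(OCc3ccccc3)cc2OCc2ccccc2)c(OCc2ccccc2)c1Cc1c(OC)cc(OCc2ccccc2)c(C(=O)C2=C(C)CC(O[Si](C)(C)C)=CC2(OC)OC)c1OCc1ccccc1 | intermediate
25 | hexabenzyl ring C aryl 2-methoxy-6-methyl-4-(trimethylsilyloxy)phenyl ketone (not isolated) | COc1cc(OCc2ccccc2)c(C(=O)c2c(C)cc(OCc3ccccc3)cc2OCc2ccccc2)c(OCc2ccccc2)c1Cc1c(OC)cc(OCc2ccccc2)c(C(=O)c2c(C)cc(O[Si](C)(C)C)cc2OC)c1OCc1ccccc1 | intermediate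
26 | [2,6-bis(benzyloxy)-3-({2,4-bis(benzyloxy)-3-[2,4-bis(benzyloxy)-6-methylbenzoyl]-6-methoxyphenyl}methyl)-4-methoxyphenyl](4-hydroxy-2-methoxy-6-methylphenyl)methanone (hexabenzyl ether of the target, d4 hydroxyl free) | COc1cc(OCc2ccccc2)c(C(=O)c2c(C)cc(OCc3ccccc3)cc2OCc2ccccc2)c(OCc2ccccc2)c1Cc1c(OC)cc(OCc2ccccc2)c(C(=O)c2c(C)cc(O)cc2OC)c1OCc1ccccc1 | intermediate
27 | [3-({3-(2,4-dihydroxy-6-methylbenzoyl)-2,4-dihydroxy-6-methoxyphenyl}methyl)-2,6-dihydroxy-4-methoxyphenyl](4-hydroxy-2-methoxy-6-methylphenyl)methanone (CNP0596095.0) | COc1cc(O)c(C(=O)c2c(C)cc(O)cc2O)c(O)c1Cc1c(OC)cc(O)c(C(=O)c2c(C)cc(O)cc2OC)c1O | target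

## Step count and risks

Total step count: 17 (12 on the main line, 2 for the ring B bromide, 3 for the diene).
Longest linear sequence: 12 steps (steps 1, 2, 5, 6, 7, 8, 9, 10, 11, 12, 16, 17).

Steps most likely to fail:

Step 16. The labile ketene-acetal diene may decompose or lose its silyl group before it adds to the β-methyl ynone, whose triple bond is shielded by the two ortho benzyloxy groups of ring C, and attack at the carbonyl carbon may compete. Fallback: the dienophile is changed to an allenyl ketone. It sets out from aldehyde 14. Barbier propargylation (propargyl bromide, Zn, THF–aq NH4Cl, 0 °C) should give the homopropargylic alcohol F1. Dess–Martin oxidation followed by stirring with catalytic Et3N should give the allenyl ketone F2, a far more reactive and less hindered dienophile. Diene 23 should add to the conjugated C=C of F2 at or below room temperature with the same orientation (CH2 terminus of the diene to the central allene carbon), giving the methylidenecyclohexene cycloadduct F3 (not isolated). Loss of methanol and shift of the exocyclic double bond into the ring give aryl silyl ether 25, and the acid work-up of step 16 returns the route at 26. This rests on the known Diels–Alder reactions of allenic esters and ketones with alkoxy silyloxy dienes that give ortho-alkyl arenes.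

Step 9. On heating, the ortho-quinone methide may add to a second Mannich base or to product 13 (oligomers), and reversible fragmentation of the methylene bridge may scramble the two halves into symmetrical dimers. Fallback: the bridge is made first on a symmetrical compound and the two aldehydes are told apart afterwards. It sets out from 2. Condensation with aqueous CH2O (0.4 equiv, 1% aq NaOH, rt, then dilute HCl) should give 3,3'-methylenebis(2,6-dihydroxy-4-methoxybenzaldehyde) F4. Fourfold O-benzylation (BnBr, K2CO3, DMF, 60 °C) should give the tetrabenzyl dialdehyde F5. Addition of one equivalent of aryllithium 7 (from 6 as in step 5, THF, −78 °C) should give the mono-adduct carbinol F6; this desymmetrisation is statistical, so F6 has to be separated from the bis-adduct and from unreacted F5, which is recycled. Dess–Martin oxidation of the carbinol, which leaves the aldehyde untouched, returns the route at 14.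

Step 1. Methylation may not stop at the monoether or may partly occur at a chelated ortho hydroxyl, giving mixtures of ethers that are hard to separate. Fallback: all three hydroxyls are methylated and the two ortho ethers are then removed selectively. It sets out from 1. Exhaustive methylation (MeI, 4 equiv, K2CO3, DMF, rt) should give 2,4,6-trimethoxybenzaldehyde F7. AlCl3 (3 equiv, CH2Cl2, 0 °C → rt; aq HCl) should cleave only the two methyl ethers that can chelate aluminium together with the formyl oxygen, which returns the route at 2.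

Further compounds
F1 | step 16 | 1-[2,6-bis(benzyloxy)-3-({2,4-bis(benzyloxy)-3-[2,4-bis(benzyloxy)-6-methylbenzoyl]-6-methoxyphenyl}methyl)-4-methoxyphenyl]but-3-yn-1-ol (racemic) | COc1cc(OCc2ccccc2)c(C(=O)c2c(C)cc(OCc3ccccc3)cc2OCc2ccccc2)c(OCc2ccccc2)c1Cc1c(OC)cc(OCc2ccccc2)c(C(O)CC#C)c1OCc1ccccc1
F2 | step 16 | 1-[2,6-bis(benzyloxy)-3-({2,4-bis(benzyloxy)-3-[2,4-bis(benzyloxy)-6-methylbenzoyl]-6-methoxyphenyl}methyl)-4-methoxyphenyl]buta-2,3-dien-1-one | COc1cc(OCc2ccccc2)c(C(=O)c2c(C)cc(OCc3ccccc3)cc2OCc2ccccc2)c(OCc2ccccc2)c1Cc1c(OC)cc(OCc2ccccc2)c(C(=O)C=C=C)c1OCc1ccccc1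
F3 | step 16 | hexabenzyl ring C aryl 2,2-dimethoxy-6-methylidene-4-(trimethylsilyloxy)cyclohex-3-en-1-yl ketone (racemic cycloadduct, not isolated) | COc1cc(OCc2ccccc2)c(C(=O)c2c(C)cc(OCc3ccccc3)cc2OCc2ccccc2)c(OCc2ccccc2)c1Cc1c(OC)cc(OCc2ccccc2)c(C(=O)C2C(=C)CC(O[Si](C)(C)C)=CC2(OC)OC)c1OCc1ccccc1
F4 | step 9 | 3,3'-methylenebis(2,6-dihydroxy-4-methoxybenzaldehyde) | COc1cc(O)c(C=O)c(O)c1Cc1c(OC)cc(O)c(C=O)c1O
F5 | step 9 | 3,3'-methylenebis[2,6-bis(benzyloxy)-4-methoxybenzaldehyde] | COc1cc(OCc2ccccc2)c(C=O)c(OCc2ccccc2)c1Cc1c(OC)cc(OCc2ccccc2)c(C=O)c1OCc1ccccc1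
F6 | step 9 | 2,6-bis(benzyloxy)-3-[(2,4-bis(benzyloxy)-3-{[2,4-bis(benzyloxy)-6-methylphenyl](hydroxy)methyl}-6-methoxyphenyl)methyl]-4-methoxybenzaldehyde (racemic) | COc1cc(OCc2ccccc2)c(C(O)c2c(C)cc(OCc3ccccc3)cc2OCc2ccccc2)c(OCc2ccccc2)c1Cc1c(OC)cc(OCc2ccccc2)c(C=O)c1OCc1ccccc1
F7 | step 1 | 2,4,6-trimethoxybenzaldehyde | COc1cc(OC)c(C=O)c(OC)c1
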